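**Plan**

- Numbering used for every compound: C1 is the ring carbon bearing OH and C7H2OBz, then C2 (OBz), C3=C4, C5 (OBz), C6 (OH). The feature that enables the key step is the cis-diol on the adjacent ring carbons C1 (tertiary) and C6 (secondary) of the cyclohexene, opposite the cis ring alkene C3=C4. This is the pattern left by a metal-bridged reductive coupling of a C1 ketone with a C6 aldehyde across a Z alkene.
- Retrosynthesis: cut the three benzoate C–O bonds, then the ring bond C1–C6 (pinacol). Then take C3=C4 back to an alkyne and C1=O back to a 1,1-disubstituted alkene, and cut C2–C3 (alkynylation).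
- Forward: the chain is joined at C2–C3 from 2-(silyloxymethyl)acrolein (C1, C2, C7) and the alkyne made from (S)-glyceraldehyde acetonide (C3–C6). Protecting groups are exchanged on the rigid enyne. Ozonolysis, Lindlar reduction and oxidation then give the Z keto-aldehyde, and its samarium diiodide closure forms the only ring.
- Stereochemistry: C5 comes from glyceraldehyde, C2 from the catalyst-controlled alkynylation, and C1 and C6 from the samarium-bridged closure steered by C2 and C5.
- End game: acetonide on the new diol, desilylation, tribenzoylation, acetonide hydrolysis.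

Key step: step 11

Assumption: the (R,R)-ProPhenol–zinc catalyst is taken to deliver the alkynyl group to the Re face of enal 3, the sense that gives the 2R alcohol; if it delivers to the Si face, the (S,S) ligand is used with no other change.

**Step 1**
Reactants: 1 2-methylenepropane-1,3-diol
Product: 2 2-[(tert-butyldiphenylsilyloxy)methyl]prop-2-en-1-ol
Conditions: 1 (3 equiv), TBDPSCl (1 equiv), imidazole, THF, 0 °C → rt
Reagents that add atoms: tert-butyldiphenylsilyl chloride, CC(C)(C)[Si](Cl)(c1ccccc1)c1ccccc1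
Why: Silyl ether formation on a symmetrical diol used in excess, so the mono-ether should dominate and the surplus diol is washed out with water; TBDPS is chosen for O7 so that a primary TBS ether at O6 can later be removed beside it.

**Step 2**
Reactants: 2 2-[(tert-butyldiphenylsilyloxy)methyl]prop-2-en-1-ol
Product: 3 2-[(tert-butyldiphenylsilyloxy)methyl]prop-2-enal
Conditions: activated MnO2 (15 equiv), CH2Cl2, rt
Reagents that add atoms: none
Why: Manganese dioxide oxidation of an allylic alcohol stops at the enal and leaves the silyl ether alone; the enal is used fresh because 2-substituted acroleins dimerise on standing.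

**Step 3**
Reactants: 4 (S)-2,3-O-isopropylideneglyceraldehyde
Product: 5 (4R)-4-ethynyl-2,2-dimethyl-1,3-dioxolane
Conditions: dimethyl (1-diazo-2-oxopropyl)phosphonate, K2CO3, MeOH, 0 °C → rt
Reagents that add atoms: dimethyl (1-diazo-2-oxopropyl)phosphonate, COP(=O)(OC)C(=[N+]=[N-])C(C)=O
Why: Seyferth–Gilbert homologation in the Ohira–Bestmann variant should turn the α-alkoxy aldehyde into the terminal alkyne under mild carbonate conditions without epimerising C5 (the reagent supplies C3); the volatile alkyne is carried on as a solution.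

**Step 4**
Reactants: 3 2-[(tert-butyldiphenylsilyloxy)methyl]prop-2-enal; 5 (4R)-4-ethynyl-2,2-dimethyl-1,3-dioxolane
Product: 7 (3R)-4-[(tert-butyldiphenylsilyloxy)methyl]-1-[(4R)-2,2-dimethyl-1,3-dioxolan-4-yl]pent-4-en-1-yn-3-ol, via methylzinc acetylide 6 (not isolated)
Conditions: 5 (2.5 equiv, excess recovered), Me2Zn (3 equiv), (R,R)-ProPhenol (20 mol %), Ph3P=O (40 mol %), toluene, 0 °C; then 3, 4 °C
Reagents that add atoms: none
Why: Zinc–ProPhenol catalysed asymmetric alkynylation of an enal, in which the alkynylzinc formed from 5 and Me2Zn adds 1,2 to the aldehyde inside the chiral dinuclear zinc pocket on the Re face and so should set C2 as R under catalyst control, the C5 centre of the alkyne lying four atoms from the new centre.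

**Step 5**
Reactants: 7 (3R)-4-[(tert-butyldiphenylsilyloxy)methyl]-1-[(4R)-2,2-dimethyl-1,3-dioxolan-4-yl]pent-4-en-1-yn-3-ol
Product: 8 (2R,5R)-6-[(tert-butyldiphenylsilyloxy)methyl]hept-6-en-3-yne-1,2,5-triol
Conditions: AcOH/H2O (4:1), 40 °C
Reagents that add atoms: none
Why: Acid hydrolysis of a terminal isopropylidene acetal, which the primary TBDPS ether tolerates; it is placed here, while the chain is a rigid alkyne with no ketone, so that the freed C5 hydroxyl has no carbonyl to close onto.

**Step 6**
Reactants: 8 (2R,5R)-6-[(tert-butyldiphenylsilyloxy)methyl]hept-6-en-3-yne-1,2,5-triol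
Product: 9 (2R,5R)-1,2,5-tris(tert-butyldimethylsilyloxy)-6-[(tert-butyldiphenylsilyloxy)methyl]hept-6-en-3-yne
Conditions: TBSOTf (3.6 equiv), 2,6-lutidine, CH2Cl2, −78 → 0 °C
Reagents that add atoms: tert-butyldimethylsilyl trifluoromethanesulfonate, CC(C)(C)[Si](C)(C)OS(=O)(=O)C(F)(F)F
Why: Exhaustive silylation with the silyl triflate and a hindered base should cover the primary hydroxyl and both secondary propargylic hydroxyls in one operation.

**Step 7**
Reactants: 9 (2R,5R)-1,2,5-tris(tert-butyldimethylsilyloxy)-6-[(tert-butyldiphenylsilyloxy)methyl]hept-6-en-3-yne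
Product: 10 (2R,5R)-2,5-bis(tert-butyldimethylsilyloxy)-6-[(tert-butyldiphenylsilyloxy)methyl]hept-6-en-3-yn-1-ol
Conditions: CSA (0.1 equiv), MeOH/CH2Cl2 (1:1), 0 °C
Reagents that add atoms: none
Why: Selective acid methanolysis of a primary TBS ether, which cleaves faster than the two secondary TBS ethers and the far more acid-stable primary TBDPS ether, should free O6 only.

**Step 8**
Reactants: 10 (2R,5R)-2,5-bis(tert-butyldimethylsilyloxy)-6-[(tert-butyldiphenylsilyloxy)methyl]hept-6-en-3-yn-1-ol
Product: 12 (3R,6R)-3,6-bis(tert-butyldimethylsilyloxy)-1-(tert-butyldiphenylsilyloxy)-7-hydroxyhept-4-yn-2-one, via secondary ozonide 11 (not isolated)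
Conditions: O3, CH2Cl2, −78 °C (Sudan Red 7B end-point); then PPh3, −78 °C → rt
Reagents that add atoms: ozone, [O-][O+]=O
Why: Ozonolysis with reductive work-up should cleave the 1,1-disubstituted alkene to the C1 ketone, because ozone adds to alkenes much faster than to an internal alkyne that is also shielded between two silyloxy carbons, and the dye end-point stops the addition there.

**Step 9**
Reactants: 12 (3R,6R)-3,6-bis(tert-butyldimethylsilyloxy)-1-(tert-butyldiphenylsilyloxy)-7-hydroxyhept-4-yn-2-one
Product: 13 (3R,6R,4Z)-3,6-bis(tert-butyldimethylsilyloxy)-1-(tert-butyldiphenylsilyloxy)-7-hydroxyhept-4-en-2-one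
Conditions: H2 (1 atm), Lindlar catalyst (Pd/CaCO3, Pb), quinoline, EtOAc, rt
Reagents that add atoms: none
Why: Lindlar semi-hydrogenation delivers H2 syn on poisoned palladium and should give the Z alkene (C3=C4) without touching the ketone or the silyl ethers.

**Step 10**
Reactants: 13 (3R,6R,4Z)-3,6-bis(tert-butyldimethylsilyloxy)-1-(tert-butyldiphenylsilyloxy)-7-hydroxyhept-4-en-2-one
Product: 14 (2R,5R,3Z)-2,5-bis(tert-butyldimethylsilyloxy)-7-(tert-butyldiphenylsilyloxy)-6-oxohept-3-enal
Conditions: Dess–Martin periodinane, NaHCO3, CH2Cl2, 0 °C → rt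
Reagents that add atoms: none
Why: Dess–Martin oxidation under bicarbonate buffer is neutral enough that the allylic α-silyloxy centres C2 and C5 should neither epimerise nor let the alkene move into conjugation; the keto-aldehyde is passed through a short silica pad and used at once.

**Step 11**
Reactants: 14 (2R,5R,3Z)-2,5-bis(tert-butyldimethylsilyloxy)-7-(tert-butyldiphenylsilyloxy)-6-oxohept-3-enal
Product: 15 (1S,2R,5R,6S)-2,5-bis(tert-butyldimethylsilyloxy)-1-[(tert-butyldiphenylsilyloxy)methyl]cyclohex-3-ene-1,6-diol (target numbering)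
Conditions: SmI2 (2.5 equiv), t-BuOH (2.5 equiv), THF, slow addition of 14 to 0.01 M, −78 → −40 °C
Reagents that add atoms: none
Why: SmI2 transfers an electron to the more easily reduced C6 aldehyde, the samarium(III) ketyl attacks the carbon of the C1 ketone held on the same metal (6-exo-trig closure, C1=O exocyclic to the forming ring) and a second electron completes the samarium(III) 1,6-diolate, so the C1–C6 bond and the cyclohexene ring form together. The closest known reaction type is the SmI2 pinacol cyclisation of sugar-derived 1,6-dialdehydes and keto-aldehydes to cis-diol cyclitols. The Z alkene holds C1 and C6 within bonding distance, and the ring should close through a half-chair in which the C2 and C5 silyloxy groups, trans to each other, are both pseudo-equatorial. At C6 the aldehyde oxygen takes the equatorial position anti to the neighbouring C5–OTBS (dipole and steric avoidance), which gives 6S. At C1 the samarium bridge forces O1 cis to O6, hence axial, and this lets the large CH2OTBDPS arm lie equatorial, which gives 1S with O1 cis to O2. The step needs cis over trans coupling (secured by the samarium chelate), one diol face out of two (secured by the C2 and C5 silyl ethers as described) and coupling in preference to β-loss of a silyloxy group or dimerisation (secured by poorly leaving silyl ethers, low temperature, no HMPA and high dilution).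

**Step 12**
Reactants: 15 (1S,2R,5R,6S)-2,5-bis(tert-butyldimethylsilyloxy)-1-[(tert-butyldiphenylsilyloxy)methyl]cyclohex-3-ene-1,6-diol
Product: 16 1,6-O-isopropylidene acetal of 15, (1S,2R,5R,6S)
Conditions: 2-methoxypropene, PPTS (cat.), CH2Cl2, 0 °C → rt
Reagents that add atoms: 2-methoxypropene, C=C(C)OC
Why: Acid-catalysed ketalisation of the cis-1,6-diol, the only free hydroxyls, should give the cis-fused dioxolane while the silyl ethers survive anhydrous PPTS.

**Step 13**
Reactants: 16 1,6-O-isopropylidene acetal of 15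
Product: 17 (1R,2R,5R,6S)-1-(hydroxymethyl)-1,6-O-isopropylidenecyclohex-3-ene-1,2,5,6-tetrol (target numbering; the C1 descriptor changes by priority only)
Conditions: TBAF (4 equiv), THF, 0 °C → rt
Reagents that add atoms: none
Why: Fluoride desilylation should remove both TBS ethers and the TBDPS ether, the acetonide being inert to fluoride.

**Step 14**
Reactants: 17 (1R,2R,5R,6S)-1-(hydroxymethyl)-1,6-O-isopropylidenecyclohex-3-ene-1,2,5,6-tetrol
Product: 18 [(1R,2R,5R,6S)-2,5-bis(benzoyloxy)-1,6-(isopropylidenedioxy)cyclohex-3-en-1-yl]methyl benzoate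
Conditions: BzCl (4.5 equiv), pyridine, DMAP (cat.), CH2Cl2, 0 °C → rt
Reagents that add atoms: benzoyl chloride, O=C(Cl)c1ccccc1
Why: DMAP-catalysed acylation should benzoylate the primary O7 and the two allylic secondary hydroxyls O2 and O5 while the 1,6-diol stays masked.

**Step 15**
Reactants: 18 [(1R,2R,5R,6S)-2,5-bis(benzoyloxy)-1,6-(isopropylidenedioxy)cyclohex-3-en-1-yl]methyl benzoate
Product: 19 [(1S,2R,5R,6S)-2,5-bis(benzoyloxy)-1,6-dihydroxycyclohex-3-en-1-yl]methyl benzoate (CNP0128482.1)
Conditions: TFA/H2O (9:1), 0 °C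
Reagents that add atoms: none
Why: Aqueous acid hydrolysis of the isopropylidene acetal should free the cis-diol, since benzoates are stable to cold aqueous TFA and acyl migration, which is base-promoted, is not expected.

**Compound list**

1 | 2-methylenepropane-1,3-diol | C=C(CO)CO | starting material
2 | 2-[(tert-butyldiphenylsilyloxy)methyl]prop-2-en-1-ol | C=C(CO)CO[Si](c1ccccc1)(c1ccccc1)C(C)(C)C | intermediate
3 | 2-[(tert-butyldiphenylsilyloxy)methyl]prop-2-enal | C=C(C=O)CO[Si](c1ccccc1)(c1ccccc1)C(C)(C)C | intermediate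
4 | (S)-2,3-O-isopropylideneglyceraldehyde | O=C[C@@H]1COC(C)(C)O1 | starting material
5 | (4R)-4-ethynyl-2,2-dimethyl-1,3-dioxolane | C#C[C@@H]1COC(C)(C)O1 | intermediate
6 | methyl{[(4R)-2,2-dimethyl-1,3-dioxolan-4-yl]ethynyl}zinc | C[Zn]C#C[C@@H]1COC(C)(C)O1 | intermediate
7 | (3R)-4-[(tert-butyldiphenylsilyloxy)methyl]-1-[(4R)-2,2-dimethyl-1,3-dioxolan-4-yl]pent-4-en-1-yn-3-ol | C=C(CO[Si](c1ccccc1)(c1ccccc1)C(C)(C)C)[C@H](O)C#C[C@@H]1COC(C)(C)O1 | intermediate
8 | (2R,5R)-6-[(tert-butyldiphenylsilyloxy)methyl]hept-6-en-3-yne-1,2,5-triol | C=C(CO[Si](c1ccccc1)(c1ccccc1)C(C)(C)C)[C@H](O)C#C[C@@H](O)CO | intermediate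
9 | (2R,5R)-1,2,5-tris(tert-butyldimethylsilyloxy)-6-[(tert-butyldiphenylsilyloxy)methyl]hept-6-en-3-yne | C=C(CO[Si](c1ccccc1)(c1ccccc1)C(C)(C)C)[C@H](O[Si](C)(C)C(C)(C)C)C#C[C@@H](O[Si](C)(C)C(C)(C)C)CO[Si](C)(C)C(C)(C)C | intermediate
10 | (2R,5R)-2,5-bis(tert-butyldimethylsilyloxy)-6-[(tert-butyldiphenylsilyloxy)methyl]hept-6-en-3-yn-1-ol | C=C(CO[Si](c1ccccc1)(c1ccccc1)C(C)(C)C)[C@H](O[Si](C)(C)C(C)(C)C)C#C[C@@H](O[Si](C)(C)C(C)(C)C)CO | intermediate
11 | 3-[(1R,4R)-1,4-bis(tert-butyldimethylsilyloxy)-5-hydroxypent-2-yn-1-yl]-3-[(tert-butyldiphenylsilyloxy)methyl]-1,2,4-trioxolane (both epimers at the ring carbon) | C1(CO[Si](c2ccccc2)(c2ccccc2)C(C)(C)C)(OCOO1)[C@H](O[Si](C)(C)C(C)(C)C)C#C[C@@H](O[Si](C)(C)C(C)(C)C)CO | intermediate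
12 | (3R,6R)-3,6-bis(tert-butyldimethylsilyloxy)-1-(tert-butyldiphenylsilyloxy)-7-hydroxyhept-4-yn-2-one | O=C(CO[Si](c1ccccc1)(c1ccccc1)C(C)(C)C)[C@H](O[Si](C)(C)C(C)(C)C)C#C[C@@H](O[Si](C)(C)C(C)(C)C)CO | intermediate
13 | (3R,6R,4Z)-3,6-bis(tert-butyldimethylsilyloxy)-1-(tert-butyldiphenylsilyloxy)-7-hydroxyhept-4-en-2-one | O=C(CO[Si](c1ccccc1)(c1ccccc1)C(C)(C)C)[C@H](O[Si](C)(C)C(C)(C)C)/C=C\[C@@H](O[Si](C)(C)C(C)(C)C)CO | intermediate
14 | (2R,5R,3Z)-2,5-bis(tert-butyldimethylsilyloxy)-7-(tert-butyldiphenylsilyloxy)-6-oxohept-3-enal | O=C[C@H](O[Si](C)(C)C(C)(C)C)/C=C\[C@@H](O[Si](C)(C)C(C)(C)C)C(=O)CO[Si](c1ccccc1)(c1ccccc1)C(C)(C)C | intermediate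
15 | (1S,2R,5R,6S)-2,5-bis(tert-butyldimethylsilyloxy)-1-[(tert-butyldiphenylsilyloxy)methyl]cyclohex-3-ene-1,6-diol | CC(C)(C)[Si](OC[C@@]1(O)[C@H](O[Si](C)(C)C(C)(C)C)C=C[C@@H](O[Si](C)(C)C(C)(C)C)[C@@H]1O)(c1ccccc1)c1ccccc1 | intermediate
16 | 1,6-O-isopropylidene acetal of 15, (1S,2R,5R,6S) | CC(C)(C)[Si](OC[C@@]1(OC(C)(C)O2)[C@H](O[Si](C)(C)C(C)(C)C)C=C[C@@H](O[Si](C)(C)C(C)(C)C)[C@@H]12)(c1ccccc1)c1ccccc1 | intermediate
17 | (1R,2R,5R,6S)-1-(hydroxymethyl)-1,6-O-isopropylidenecyclohex-3-ene-1,2,5,6-tetrol | OC[C@@]1(OC(C)(C)O2)[C@H](O)C=C[C@@H](O)[C@@H]12 | intermediate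
18 | [(1R,2R,5R,6S)-2,5-bis(benzoyloxy)-1,6-(isopropylidenedioxy)cyclohex-3-en-1-yl]methyl benzoate | O=C(OC[C@@]1(OC(C)(C)O2)[C@H](OC(=O)c3ccccc3)C=C[C@@H](OC(=O)c3ccccc3)[C@@H]12)c1ccccc1 | intermediate
19 | [(1S,2R,5R,6S)-2,5-bis(benzoyloxy)-1,6-dihydroxycyclohex-3-en-1-yl]methyl benzoate | O=C(OC[C@@]1(O)[C@H](OC(=O)c2ccccc2)C=C[C@@H](OC(=O)c2ccccc2)[C@@H]1O)c1ccccc1 | target

**Totals**

Total step count: 15.
Longest linear sequence: 14 steps (from 1 through steps 1, 2 and 4–15); the branch from 4 joins at step 4 after one step.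

**Steps most likely to fail**

Step 11. Reductive loss of a silyloxy group next to a carbonyl, intermolecular coupling, or closure on the other diol face could compete with the wanted cyclisation. The fallback sets out from 14 and comes back at 15, and it makes no new isolated compound (F0). The C1–C6 bond is made by a tin hydride radical chain instead of electron transfer (Bu3SnH, Et3B/air, toluene, 0 °C → rt). The stannyl radical adds to the aldehyde oxygen, the O-stannyl ketyl radical at C6 adds to the C1 carbonyl, and the tin alkoxide is hydrolysed on work-up. No carbanion or metal enolate arises, so a silyloxy group beside a carbonyl cannot be expelled, and the cis-diol is again expected from bridging through tin. This is the known tin hydride pinacol cyclisation of 1,5- and 1,6-dicarbonyl compounds.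

Step 4. Poor facial control or sluggish 1,2-addition with an α-branched acrolein, together with its tendency to polymerise, could erode the C2 configuration or the conversion. The fallback sets out from 3 and 5 and comes back at 7. The lithium acetylide of 5 (n-BuLi, THF, −78 °C) adds to 3 without facial control to give (3RS)-4-[(tert-butyldiphenylsilyloxy)methyl]-1-[(4R)-2,2-dimethyl-1,3-dioxolan-4-yl]pent-4-en-1-yn-3-ol F1. MnO2 oxidises both epimers to the single cross-conjugated ynone 4-[(tert-butyldiphenylsilyloxy)methyl]-1-[(4R)-2,2-dimethyl-1,3-dioxolan-4-yl]pent-4-en-1-yn-3-one F2. Corey–Bakshi–Shibata reduction with the (S)-oxazaborolidine and catecholborane (toluene, −78 °C) then returns 7 as the 2R alcohol, the slim alkynyl arm acting as the small group and the branched alkenyl arm as the large one.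

Step 8. Ozone attacking the alkyne as well, or over-oxidation past the ketone, could consume the enyne. The fallback sets out from 10 and comes back at 12. Catalytic OsO4 with NMO (acetone/H2O, rt), which leaves internal alkynes alone, dihydroxylates the 1,1-disubstituted alkene to (2R,5R)-2,5-bis(tert-butyldimethylsilyloxy)-6-[(tert-butyldiphenylsilyloxy)methyl]hept-3-yne-1,6,7-triol F3 (both C6 epimers). NaIO4 (THF/H2O, 0 °C) then cleaves the 1,2-diol to ketone 12.

**Further compounds**

F0 | step 11 | none | none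
F1 | step 4 | (3RS)-4-[(tert-butyldiphenylsilyloxy)methyl]-1-[(4R)-2,2-dimethyl-1,3-dioxolan-4-yl]pent-4-en-1-yn-3-ol | C=C(CO[Si](c1ccccc1)(c1ccccc1)C(C)(C)C)C(O)C#C[C@@H]1COC(C)(C)O1
F2 | step 4 | 4-[(tert-butyldiphenylsilyloxy)methyl]-1-[(4R)-2,2-dimethyl-1,3-dioxolan-4-yl]pent-4-en-1-yn-3-one | C=C(CO[Si](c1ccccc1)(c1ccccc1)C(C)(C)C)C(=O)C#C[C@@H]1COC(C)(C)O1
F3 | step 8 | (2R,5R)-2,5-bis(tert-butyldimethylsilyloxy)-6-[(tert-butyldiphenylsilyloxy)methyl]hept-3-yne-1,6,7-triol (both C6 epimers) | OC[C@H](O[Si](C)(C)C(C)(C)C)C#C[C@@H](O[Si](C)(C)C(C)(C)C)C(O)(CO)CO[Si](c1ccccc1)(c1ccccc1)C(C)(C)C
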